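Ring B is disconnected as a 2-aryloxy-5-methylcyclohexane-1,3-dione: C1' bears the crowded diaryl ether oxygen, C2' and C6' are the carbonyls that become the phenol carbon and the hydroxymethyl-bearing carbon, C4' carries the methyl group. The ether bond is thus made by phenoxide alkylation at an sp3 carbon, and one Michael–Dieckmann operation between the resulting 4-aryloxyacetoacetate and methyl crotonate forms C3'–C4' and C1'–C6' and closes ring B. The precursor is ring A, complete with the silyl-protected (S)-carbinol side chain and a tert-butyl ester, linked through oxygen to a methyl acetoacetate chain. Decarboxylation, enol triflate carbonylation and dehydrogenation then unveil the arene.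

Key step: step 10

Assumption: electrophilic bromination of the tert-butyl salicylate is taken to go mainly para to the free hydroxyl (ortho to the methoxy group); a minor isomer brominated ortho to the hydroxyl would be removed at that stage.

Abbreviation: Ar = 2-(tert-butoxycarbonyl)-4-[(1S)-3-hydroxy-3-methyl-1-(triisopropylsilyloxy)butyl]-3-methoxyphenyl, i.e. ring A bound through the oxygen on its C6. All intermediates with sp3 carbons in ring B are diastereomer mixtures at those carbons; aromatisation erases them.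

Step 1
Reactants: 1 2-hydroxy-6-methoxybenzoic acid
Product: 2 tert-butyl 2-hydroxy-6-methoxybenzoate
Conditions: Cl3CC(=NH)OtBu (2 equiv), CH2Cl2–cyclohexane, rt
Reagents that add atoms: tert-butyl 2,2,2-trichloroacetimidate, CC(C)(C)OC(=N)C(Cl)(Cl)Cl
Why: Imidate esterification, in which the acid protonates the imidate and its carboxylate oxygen captures the tert-butyl cation, should work on this hindered acid because the carbonyl carbon is not attacked and the hydrogen-bonded phenol stays free; the tert-butyl ester is chosen because it resists the enolate, methoxide and hydroxide chemistry of steps 10 and 11.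

Step 2
Reactants: 2 tert-butyl 2-hydroxy-6-methoxybenzoate
Product: 3 tert-butyl 3-bromo-6-hydroxy-2-methoxybenzoate
Conditions: NBS (1.0 equiv), MeCN, 0 °C
Reagents that add atoms: N-bromosuccinimide, O=C1CCC(=O)N1Br
Why: Electrophilic aromatic bromination of a phenol in a polar solvent should go para to the free hydroxyl, a carbon that the ortho methoxy group activates as well.

Step 3
Reactants: 3 tert-butyl 3-bromo-6-hydroxy-2-methoxybenzoate
Product: 4 tert-butyl 6-(benzyloxy)-3-bromo-2-methoxybenzoate
Conditions: BnBr, K2CO3, DMF, 50 °C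
Reagents that add atoms: benzyl bromide, BrCc1ccccc1
Why: Williamson etherification of the phenoxide masks the acidic phenol before the organolithium step.

Step 4
Reactants: 4 tert-butyl 6-(benzyloxy)-3-bromo-2-methoxybenzoate
Product: 7 tert-butyl 6-(benzyloxy)-3-formyl-2-methoxybenzoate, via aryllithium 5 (not isolated), via hemiaminolate 6 (not isolated)
Conditions: n-BuLi (1.05 equiv), THF, −78 °C; DMF, −78 → 0 °C; 1 M HCl, 0 °C
Reagents that add atoms: N,N-dimethylformamide, CN(C)C=O
Why: Bromine–lithium exchange at −78 °C outruns any addition to the di-ortho-substituted tert-butyl ester, and formylation of the aryllithium with DMF is a standard route to an aryl aldehyde.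

Step 5
Reactants: 7 tert-butyl 6-(benzyloxy)-3-formyl-2-methoxybenzoate; 8 (2-methylallyl)magnesium chloride
Product: 10 tert-butyl 6-(benzyloxy)-3-[(1S)-1-hydroxy-3-methylbut-3-en-1-yl]-2-methoxybenzoate, via borinate 9 (not isolated)
Conditions: (−)-Ipc2BOMe [from (+)-α-pinene], 8, Et2O, −78 °C → rt; 7, −78 °C; NaOH, H2O2, rt
Reagents that add atoms: none
Why: Brown asymmetric allylboration, in which the chair transition state of B-(2-methylallyl)diisopinocampheylborane is reagent-controlled and delivers the allyl group to the Si face of the aryl aldehyde, should set the (S)-carbinol centre (the sense in which this reagent gives (S)-1-phenylbut-3-en-1-ol from benzaldehyde).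

Step 6
Reactants: 10 tert-butyl 6-(benzyloxy)-3-[(1S)-1-hydroxy-3-methylbut-3-en-1-yl]-2-methoxybenzoate
Product: 11 tert-butyl 6-(benzyloxy)-2-methoxy-3-[(1S)-3-methyl-1-(triisopropylsilyloxy)but-3-en-1-yl]benzoate
Conditions: iPr3SiOTf, 2,6-lutidine, CH2Cl2, −78 → 0 °C
Reagents that add atoms: triisopropylsilyl trifluoromethanesulfonate, CC(C)[Si](OS(=O)(=O)C(F)(F)F)(C(C)C)C(C)C
Why: Silylation of the secondary alcohol with a silyl triflate and a hindered base touches only the O–H bond, so the configuration is kept; one bulky silyl ether is preferred to a 1,3-dioxane across the diol, which would carry a syn-diaxial methyl–methyl clash and be very acid-labile.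

Step 7
Reactants: 11 tert-butyl 6-(benzyloxy)-2-methoxy-3-[(1S)-3-methyl-1-(triisopropylsilyloxy)but-3-en-1-yl]benzoate
Product: 12 tert-butyl 6-(benzyloxy)-3-[(1S)-3-hydroxy-3-methyl-1-(triisopropylsilyloxy)butyl]-2-methoxybenzoate
Conditions: Co(acac)2 (20 mol %), PhSiH3, O2 (1 atm), THF, rt
Reagents that add atoms: dioxygen, O=O
Why: Mukaiyama hydration, in which a cobalt hydride transfers a hydrogen atom to the 1,1-disubstituted alkene and the tertiary radical is trapped by O2 and reduced, should add water in the Markovnikov sense without touching the carbinol centre.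

Step 8
Reactants: 12 tert-butyl 6-(benzyloxy)-3-[(1S)-3-hydroxy-3-methyl-1-(triisopropylsilyloxy)butyl]-2-methoxybenzoate
Product: 13 tert-butyl 6-hydroxy-3-[(1S)-3-hydroxy-3-methyl-1-(triisopropylsilyloxy)butyl]-2-methoxybenzoate
Conditions: H2 (1 atm), 10% Pd/C, EtOAc, rt
Reagents that add atoms: none
Why: Hydrogenolysis of the aryl benzyl ether under neutral conditions should free the phenol while the silyl ether, tertiary alcohol and tert-butyl ester stay inert.

Step 9
Reactants: 13 tert-butyl 6-hydroxy-3-[(1S)-3-hydroxy-3-methyl-1-(triisopropylsilyloxy)butyl]-2-methoxybenzoate; 14 methyl 4-chloro-3-oxobutanoate (methyl 4-chloroacetoacetate)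
Product: 15 methyl 4-(ArO)-3-oxobutanoate
Conditions: K2CO3, NaI (10 mol %), acetone, 50 °C
Reagents that add atoms: none
Why: Williamson etherification, an SN2 displacement of the primary α-keto chloride by the phenoxide, forms the hindered aryl–oxygen–carbon link at an sp3 carbon while the β-keto ester sits as its unreactive enolate.

Step 10
Reactants: 15 methyl 4-(ArO)-3-oxobutanoate; 16 methyl (E)-but-2-enoate (methyl crotonate)
Product: 18 2-(ArO)-4-(methoxycarbonyl)-5-methylcyclohexane-1,3-dione, via Michael adduct 17 (not isolated)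
Conditions: NaOMe (2.5 equiv), MeOH, 0 °C → reflux; then AcOH
Reagents that add atoms: none
Why: Methoxide forms the stabilised enolate at C3' (the carbon between ketone and ester of 15), which adds in a Michael reaction to the β-carbon of 16 and creates C3'–C4' in open-chain adduct 17; proton transfer then gives the enolate at the aryloxy-bearing C1', which attacks the crotonate-derived ester carbonyl C6' (Dieckmann condensation), and expulsion of methoxide with deprotonation of the acidic dione pulls the equilibria to the ring-closed salt. The closest known reaction type is the acetoacetate–crotonate Michael–Dieckmann synthesis of 5-methylcyclohexane-1,3-diones. Ring B is closed in the 6-exo-trig mode. The new centres at C1', C3' and C4' are not controlled by anything in the substrate (C1' and C3' are enolisable) and are all removed by the later decarboxylation and aromatisation, while the remote (S)-carbinol centre is not involved. The step needs chemoselective acylation of the C1' enolate by the C6' ester alone: only C3' is acidic enough to act as the Michael donor, every other enolate–ester pairing within 17 would give a four-membered ring, and the five-membered closure onto the ortho ester of ring A is shut off because that ester is a di-ortho-substituted tert-butyl ester.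

Step 11
Reactants: 18 2-(ArO)-4-(methoxycarbonyl)-5-methylcyclohexane-1,3-dione
Product: 20 2-(ArO)-5-methylcyclohexane-1,3-dione, via keto acid 19 (not isolated)
Conditions: 2 M NaOH, MeOH, 65 °C; then 2 M HCl to pH 3, 50 °C
Reagents that add atoms: none
Why: Saponification of the β-keto ester followed by decarboxylation of the β-keto acid on mild acidification should leave the symmetric dione, since the tert-butyl benzoate and the silyl ether resist hydroxide and pH 3.

Step 12
Reactants: 20 2-(ArO)-5-methylcyclohexane-1,3-dione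
Product: 21 2-(ArO)-5-methyl-3-oxocyclohex-1-en-1-yl trifluoromethanesulfonate
Conditions: PhNTf2 (1.1 equiv), iPr2NEt, DMAP (10 mol %), CH2Cl2, 0 °C → rt
Reagents that add atoms: N-phenylbis(trifluoromethanesulfonimide), O=S(=O)(N(c1ccccc1)S(=O)(=O)C(F)(F)F)C(F)(F)F
Why: O-sulfonylation of the acidic dione enol gives the vinylogous acyl triflate as a single constitutional isomer because the dione is symmetric, and the tertiary alcohol is not acidic enough to compete.

Step 13
Reactants: 21 2-(ArO)-5-methyl-3-oxocyclohex-1-en-1-yl trifluoromethanesulfonate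
Product: 22 methyl 2-(ArO)-5-methyl-3-oxocyclohex-1-ene-1-carboxylate
Conditions: Pd(OAc)2 (5 mol %), dppp (6 mol %), CO (1 atm), MeOH, Et3N, DMF, 60 °C
Reagents that add atoms: carbon monoxide, [C-]#[O+]; methanol, CO
Why: Palladium-catalysed methoxycarbonylation of an enol triflate (oxidative addition to zerovalent palladium, CO insertion, methanolysis of the acylpalladium) installs the carboxyl carbon on C6'.

Step 14
Reactants: 22 methyl 2-(ArO)-5-methyl-3-oxocyclohex-1-ene-1-carboxylate
Product: 25 tert-butyl 6-[2-hydroxy-6-(methoxycarbonyl)-4-methylphenoxy]-3-[(1S)-3-hydroxy-3-methyl-1-(triisopropylsilyloxy)butyl]-2-methoxybenzoate, via silyl dienol ether 23 (not isolated), via silylated phenol 24 (not isolated)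
Conditions: LiN(iPr)2 (2.5 equiv), Me3SiCl (3 equiv), THF, −78 °C; Pd(OAc)2 (1.1 equiv), MeCN, rt; K2CO3 (cat.), MeOH, rt
Reagents that add atoms: none
Why: Saegusa–Ito oxidation, in which divalent palladium turns the silyl dienol ether (trapped in situ, either regioisomer serving) into a palladium enolate that undergoes β-hydride elimination, gives a cyclohexadienone that tautomerises to the phenol and so erases the ring B stereocentre.

Step 15
Reactants: 25 tert-butyl 6-[2-hydroxy-6-(methoxycarbonyl)-4-methylphenoxy]-3-[(1S)-3-hydroxy-3-methyl-1-(triisopropylsilyloxy)butyl]-2-methoxybenzoate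
Product: 26 tert-butyl 6-[2-hydroxy-6-(hydroxymethyl)-4-methylphenoxy]-3-[(1S)-3-hydroxy-3-methyl-1-(triisopropylsilyloxy)butyl]-2-methoxybenzoate
Conditions: LiBH4 (4 equiv), MeOH (4 equiv), THF, 0 °C → rt; then H2O
Reagents that add atoms: none
Why: Borohydride reduction of an ester should convert the ring B methyl ester into the benzylic alcohol while the di-ortho-substituted tert-butyl ester of ring A is inert to LiBH4.

Step 16
Reactants: 26 tert-butyl 6-[2-hydroxy-6-(hydroxymethyl)-4-methylphenoxy]-3-[(1S)-3-hydroxy-3-methyl-1-(triisopropylsilyloxy)butyl]-2-methoxybenzoate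
Product: 28 6-[2-hydroxy-6-(hydroxymethyl)-4-methylphenoxy]-3-[(1S)-3-hydroxy-3-methyl-1-(triisopropylsilyloxy)butyl]-2-methoxybenzoic acid, via persilylated ester 27 (not isolated)
Conditions: Me3SiOTf (6 equiv), 2,6-lutidine (8 equiv), CH2Cl2, 0 °C; then MeOH, rt
Reagents that add atoms: none
Why: Silyl triflate cleavage of a tert-butyl ester (O-silylation of the carbonyl, loss of the tert-butyl cation as isobutene, methanolysis of the silyl ester and ethers) runs without free strong protic acid, so the benzylic carbon–oxygen bond, held as the bulky triisopropylsilyl ether, should keep its configuration.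

Step 17
Reactants: 28 6-[2-hydroxy-6-(hydroxymethyl)-4-methylphenoxy]-3-[(1S)-3-hydroxy-3-methyl-1-(triisopropylsilyloxy)butyl]-2-methoxybenzoic acid
Product: 29 3-[(1S)-1,3-dihydroxy-3-methylbutyl]-6-[2-hydroxy-6-(hydroxymethyl)-4-methylphenoxy]-2-methoxybenzoic acid
Conditions: Bu4NF (5 equiv), THF, rt → 40 °C; then dilute HCl to pH 3–4, 0 °C
Reagents that add atoms: none
Why: Fluoride-induced desilylation cleaves the Si–O bond only, so the carbinol carbon keeps its (S) configuration and the target is released.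

Compound list
1 | 2-hydroxy-6-methoxybenzoic acid | COc1cccc(O)c1C(=O)O | starting material
2 | tert-butyl 2-hydroxy-6-methoxybenzoate | COc1cccc(O)c1C(=O)OC(C)(C)C | intermediate
3 | tert-butyl 3-bromo-6-hydroxy-2-methoxybenzoate | COc1c(Br)ccc(O)c1C(=O)OC(C)(C)C | intermediate
4 | tert-butyl 6-(benzyloxy)-3-bromo-2-methoxybenzoate | COc1c(Br)ccc(OCc2ccccc2)c1C(=O)OC(C)(C)C | intermediate
5 | [4-(benzyloxy)-3-(tert-butoxycarbonyl)-2-methoxyphenyl]lithium | COc1c([Li])ccc(OCc2ccccc2)c1C(=O)OC(C)(C)C | intermediate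
6 | lithium [4-(benzyloxy)-3-(tert-butoxycarbonyl)-2-methoxyphenyl](dimethylamino)methanolate | COc1c(C(O[Li])N(C)C)ccc(OCc2ccccc2)c1C(=O)OC(C)(C)C | intermediate
7 | tert-butyl 6-(benzyloxy)-3-formyl-2-methoxybenzoate | COc1c(C=O)ccc(OCc2ccccc2)c1C(=O)OC(C)(C)C | intermediate
8 | (2-methylallyl)magnesium chloride | CC(=C)C[Mg]Cl | starting material
9 | (1S)-1-[4-(benzyloxy)-3-(tert-butoxycarbonyl)-2-methoxyphenyl]-3-methylbut-3-en-1-yl diisopinocampheylborinate | COc1c([C@@H](OB([C@@H]2C[C@@H]3C[C@H]([C@H]2C)C3(C)C)[C@@H]2C[C@@H]3C[C@H]([C@H]2C)C3(C)C)CC(C)=C)ccc(OCc2ccccc2)c1C(=O)OC(C)(C)C | intermediate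
10 | tert-butyl 6-(benzyloxy)-3-[(1S)-1-hydroxy-3-methylbut-3-en-1-yl]-2-methoxybenzoate | COc1c([C@@H](O)CC(C)=C)ccc(OCc2ccccc2)c1C(=O)OC(C)(C)C | intermediate
11 | tert-butyl 6-(benzyloxy)-2-methoxy-3-[(1S)-3-methyl-1-(triisopropylsilyloxy)but-3-en-1-yl]benzoate | COc1c([C@@H](O[Si](C(C)C)(C(C)C)C(C)C)CC(C)=C)ccc(OCc2ccccc2)c1C(=O)OC(C)(C)C | intermediate
12 | tert-butyl 6-(benzyloxy)-3-[(1S)-3-hydroxy-3-methyl-1-(triisopropylsilyloxy)butyl]-2-methoxybenzoate | COc1c([C@@H](O[Si](C(C)C)(C(C)C)C(C)C)CC(C)(C)O)ccc(OCc2ccccc2)c1C(=O)OC(C)(C)C | intermediate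
13 | tert-butyl 6-hydroxy-3-[(1S)-3-hydroxy-3-methyl-1-(triisopropylsilyloxy)butyl]-2-methoxybenzoate | COc1c([C@@H](O[Si](C(C)C)(C(C)C)C(C)C)CC(C)(C)O)ccc(O)c1C(=O)OC(C)(C)C | intermediate
14 | methyl 4-chloro-3-oxobutanoate | COC(=O)CC(=O)CCl | starting material
15 | methyl 4-{2-(tert-butoxycarbonyl)-4-[(1S)-3-hydroxy-3-methyl-1-(triisopropylsilyloxy)butyl]-3-methoxyphenoxy}-3-oxobutanoate | COC(=O)CC(=O)COc1ccc([C@@H](O[Si](C(C)C)(C(C)C)C(C)C)CC(C)(C)O)c(OC)c1C(=O)OC(C)(C)C | intermediate
16 | methyl (E)-but-2-enoate | C/C=C/C(=O)OC | starting material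
17 | dimethyl 2-[(ArO)acetyl]-3-methylpentanedioate | COC(=O)CC(C)C(C(=O)OC)C(=O)COc1ccc([C@@H](O[Si](C(C)C)(C(C)C)C(C)C)CC(C)(C)O)c(OC)c1C(=O)OC(C)(C)C | intermediate
18 | 2-(ArO)-4-(methoxycarbonyl)-5-methylcyclohexane-1,3-dione | COC(=O)C1C(C)CC(=O)C(Oc2ccc([C@@H](O[Si](C(C)C)(C(C)C)C(C)C)CC(C)(C)O)c(OC)c2C(=O)OC(C)(C)C)C1=O | intermediate
19 | 3-(ArO)-6-methyl-2,4-dioxocyclohexane-1-carboxylic acid | OC(=O)C1C(C)CC(=O)C(Oc2ccc([C@@H](O[Si](C(C)C)(C(C)C)C(C)C)CC(C)(C)O)c(OC)c2C(=O)OC(C)(C)C)C1=O | intermediate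
20 | 2-(ArO)-5-methylcyclohexane-1,3-dione | CC1CC(=O)C(Oc2ccc([C@@H](O[Si](C(C)C)(C(C)C)C(C)C)CC(C)(C)O)c(OC)c2C(=O)OC(C)(C)C)C(=O)C1 | intermediate
21 | 2-(ArO)-5-methyl-3-oxocyclohex-1-en-1-yl trifluoromethanesulfonate | CC1CC(=O)C(Oc2ccc([C@@H](O[Si](C(C)C)(C(C)C)C(C)C)CC(C)(C)O)c(OC)c2C(=O)OC(C)(C)C)=C(OS(=O)(=O)C(F)(F)F)C1 | intermediate
22 | methyl 2-(ArO)-5-methyl-3-oxocyclohex-1-ene-1-carboxylate | COC(=O)C1=C(Oc2ccc([C@@H](O[Si](C(C)C)(C(C)C)C(C)C)CC(C)(C)O)c(OC)c2C(=O)OC(C)(C)C)C(=O)CC(C)C1 | intermediate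
23 | methyl 2-(ArO)-5-methyl-3-(trimethylsilyloxy)cyclohexa-1,3-diene-1-carboxylate, tertiary hydroxyl of Ar as trimethylsilyl ether | COC(=O)C1=C(Oc2ccc([C@@H](O[Si](C(C)C)(C(C)C)C(C)C)CC(C)(C)O[Si](C)(C)C)c(OC)c2C(=O)OC(C)(C)C)C(O[Si](C)(C)C)=CC(C)C1 | intermediate
24 | tert-butyl 6-[2-hydroxy-6-(methoxycarbonyl)-4-methylphenoxy]-2-methoxy-3-[(1S)-3-methyl-1-(triisopropylsilyloxy)-3-(trimethylsilyloxy)butyl]benzoate | COC(=O)c1cc(C)cc(O)c1Oc1ccc([C@@H](O[Si](C(C)C)(C(C)C)C(C)C)CC(C)(C)O[Si](C)(C)C)c(OC)c1C(=O)OC(C)(C)C | intermediate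
25 | tert-butyl 6-[2-hydroxy-6-(methoxycarbonyl)-4-methylphenoxy]-3-[(1S)-3-hydroxy-3-methyl-1-(triisopropylsilyloxy)butyl]-2-methoxybenzoate | COC(=O)c1cc(C)cc(O)c1Oc1ccc([C@@H](O[Si](C(C)C)(C(C)C)C(C)C)CC(C)(C)O)c(OC)c1C(=O)OC(C)(C)C | intermediate
26 | tert-butyl 6-[2-hydroxy-6-(hydroxymethyl)-4-methylphenoxy]-3-[(1S)-3-hydroxy-3-methyl-1-(triisopropylsilyloxy)butyl]-2-methoxybenzoate | OCc1cc(C)cc(O)c1Oc1ccc([C@@H](O[Si](C(C)C)(C(C)C)C(C)C)CC(C)(C)O)c(OC)c1C(=O)OC(C)(C)C | intermediate
27 | trimethylsilyl 2-methoxy-6-{4-methyl-2-(trimethylsilyloxy)-6-[(trimethylsilyloxy)methyl]phenoxy}-3-[(1S)-3-methyl-1-(triisopropylsilyloxy)-3-(trimethylsilyloxy)butyl]benzoate | C[Si](C)(C)OCc1cc(C)cc(O[Si](C)(C)C)c1Oc1ccc([C@@H](O[Si](C(C)C)(C(C)C)C(C)C)CC(C)(C)O[Si](C)(C)C)c(OC)c1C(=O)O[Si](C)(C)C | intermediate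
28 | 6-[2-hydroxy-6-(hydroxymethyl)-4-methylphenoxy]-3-[(1S)-3-hydroxy-3-methyl-1-(triisopropylsilyloxy)butyl]-2-methoxybenzoic acid | OCc1cc(C)cc(O)c1Oc1ccc([C@@H](O[Si](C(C)C)(C(C)C)C(C)C)CC(C)(C)O)c(OC)c1C(=O)O | intermediate
29 | 3-[(1S)-1,3-dihydroxy-3-methylbutyl]-6-[2-hydroxy-6-(hydroxymethyl)-4-methylphenoxy]-2-methoxybenzoic acid | COc1c([C@@H](O)CC(C)(C)O)ccc(Oc2c(O)cc(C)cc2CO)c1C(=O)O | target

Total step count: 17. Longest linear sequence: 17 steps (1 to 29); 8, 14 and 16 are purchased and enter directly.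

Steps most likely to fail

Step 10. Ring closure may lag behind base-mediated loss of the open-chain adduct: reversal of the Michael addition, methoxide cleavage of the aryloxyacetyl ketone, or a second conjugate addition at C3'. The fallback makes the C1'–O bond by carbenoid insertion instead of building ring B from chains. It sets out from phenol 13 and returns at dione 20. Commercial 5-methylcyclohexane-1,3-dione (CC1CC(=O)CC(=O)C1) is converted by Regitz diazo transfer (4-acetamidobenzenesulfonyl azide, Et3N, MeCN) into 2-diazo-5-methylcyclohexane-1,3-dione F1. Decomposition of F1 with Rh2(OAc)4 in the presence of 13 should give 20 by O–H insertion of the rhodium carbenoid into the phenol, which is far less hindered than the tertiary alcohol.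

Step 16. The silyl triflate may ionise the benzylic carbon–oxygen bond or the tertiary silyl ether while the tert-butyl group leaves, with loss of configuration or elimination. The fallback unmasks the acid earlier, at a stage where the para oxygen of ring A is tied up as a vinylogous carbonate oxygen and no longer supports a benzylic cation, and uses a two-phase Brønsted acid. It sets out from 22 and returns at 28. Treatment of 22 with 85% aqueous H3PO4 in toluene at rt, a known mild cleavage of tert-butyl esters that spares silyl ethers, should give 2-methoxy-6-{[2-(methoxycarbonyl)-4-methyl-6-oxocyclohex-1-en-1-yl]oxy}-3-[(1S)-3-hydroxy-3-methyl-1-(triisopropylsilyloxy)butyl]benzoic acid F2. The sequence of step 14 with one more equivalent of LiN(iPr)2 and Me3SiCl then gives the tris(trimethylsilyl) dienol ether F3 (silyl ester, tertiary silyl ether and silyl dienol ether), Pd(OAc)2 converts it into the silylated phenol F4, and K2CO3 in MeOH followed by acidification gives 6-[2-hydroxy-6-(methoxycarbonyl)-4-methylphenoxy]-3-[(1S)-3-hydroxy-3-methyl-1-(triisopropylsilyloxy)butyl]-2-methoxybenzoic acid F5. LiBH4 reduces the methyl ester of F5 and leaves the lithium carboxylate alone, which delivers 28.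

Step 14. Enolisation may be unselective (conjugate self-addition before silylation) or the silyl dienol ether may be lost by protodesilylation before it meets palladium. The fallback avoids the base and the silyl enol ether: from 22, direct aerobic palladium-catalysed dehydrogenation of the cyclohexenone with Pd(O2CCF3)2, 2-(dimethylamino)pyridine and TsOH (buffered by the pyridine) under O2 in DMSO at 80 °C should give 25 in one operation. No new compound is made.

Further compounds
F1 | step 10 | 2-diazo-5-methylcyclohexane-1,3-dione | CC1CC(=O)C(=[N+]=[N-])C(=O)C1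
F2 | step 16 | 2-methoxy-6-{[2-(methoxycarbonyl)-4-methyl-6-oxocyclohex-1-en-1-yl]oxy}-3-[(1S)-3-hydroxy-3-methyl-1-(triisopropylsilyloxy)butyl]benzoic acid | COC(=O)C1=C(Oc2ccc([C@@H](O[Si](C(C)C)(C(C)C)C(C)C)CC(C)(C)O)c(OC)c2C(=O)O)C(=O)CC(C)C1
F3 | step 16 | trimethylsilyl 2-methoxy-6-{[2-(methoxycarbonyl)-4-methyl-6-(trimethylsilyloxy)cyclohexa-1,5-dien-1-yl]oxy}-3-[(1S)-3-methyl-1-(triisopropylsilyloxy)-3-(trimethylsilyloxy)butyl]benzoate | COC(=O)C1=C(Oc2ccc([C@@H](O[Si](C(C)C)(C(C)C)C(C)C)CC(C)(C)O[Si](C)(C)C)c(OC)c2C(=O)O[Si](C)(C)C)C(O[Si](C)(C)C)=CC(C)C1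
F4 | step 16 | trimethylsilyl 6-[2-hydroxy-6-(methoxycarbonyl)-4-methylphenoxy]-2-methoxy-3-[(1S)-3-methyl-1-(triisopropylsilyloxy)-3-(trimethylsilyloxy)butyl]benzoate | COC(=O)c1cc(C)cc(O)c1Oc1ccc([C@@H](O[Si](C(C)C)(C(C)C)C(C)C)CC(C)(C)O[Si](C)(C)C)c(OC)c1C(=O)O[Si](C)(C)C
F5 | step 16 | 6-[2-hydroxy-6-(methoxycarbonyl)-4-methylphenoxy]-3-[(1S)-3-hydroxy-3-methyl-1-(triisopropylsilyloxy)butyl]-2-methoxybenzoic acid | COC(=O)c1cc(C)cc(O)c1Oc1ccc([C@@H](O[Si](C(C)C)(C(C)C)C(C)C)CC(C)(C)O)c(OC)c1C(=O)O
F0 | step 14 | none | none
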